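**Plan**

- Retrosynthetic cuts: (a) the O1–C2 and C4–C4a bonds of the pyran ring (aryl 1,1-dimethylpropargyl ether of the hydroxyl para to the ketone); (b) the aryl–C(=O)Ph bond together with the neighbouring aryl C7–O bond (aryne plus benzoic acid); (c) the aryl–prenyl bond and a helper aryl–Si bond (two carbamate-directed metalations of a phloroglucinol bis-MOM ether).
- Enabling feature: in the benzene ring the benzoyl carbon C6 sits between C7–OH and C5–O, i.e. an ortho-hydroxyaryl ketone with an oxygen on its far side. An aryne spanning C6–C7 can take up O and C(=O)Ph from PhCO2H in one operation, and the C5 oxygen decides which end receives which.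
- Forward order: the phloroglucinol ring is kept throughout. One oxygen is singled out as a carbamate, directs SiMe3 and then prenyl to its two ortho carbons in one flask, and is then turned into the triflate leaving group. Aryne insertion of benzoic acid follows, then MOM removal, and the pyran ring is closed last by propargyl ether Claisen rearrangement and oxa-6π electrocyclisation.
- Helpers and their removal: N-silyl group (work-up of step 3), carbamate (step 4), SiMe3 and OTf (both lost in the key step), MOM groups (step 6).
- Stereochemistry: the target has no stereocentre and no E/Z-defined double bond, so none has to be set.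

Key step: step 5

Remark: in the running text, ring positions of the intermediates are given in phenol numbering (C1 carries the carbamate or triflate oxygen, C2 the silicon, C6 the prenyl group). The systematic names of 13, 15 and 16 follow lowest-locant rules and so exchange the numbers 2 and 6. Positions of the target are in chromene numbering.

**Route**

Step 1
Reactants: 1 phloroglucinol (benzene-1,3,5-triol); 2 chloromethyl methyl ether
Product: 3 3,5-bis(methoxymethoxy)phenol
Conditions: MOMCl (2.0 equiv), i-Pr2NEt, DMF, 0 °C → rt; chromatography
Reagents that add atoms: chloromethyl methyl ether, COCCl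
Why: Williamson-type O-alkylation of the phenoxides with the hard electrophile MOMCl should give a statistical mixture from which the bis-ether is separated (mono- and tris-ethers can be recycled), leaving exactly one free hydroxyl as the oxygen that later directs both metalations and departs as triflate.

Step 2
Reactants: 3 3,5-bis(methoxymethoxy)phenol; 4 isopropyl isocyanate
Product: 5 3,5-bis(methoxymethoxy)phenyl N-isopropylcarbamate
Conditions: i-PrNCO, Et3N (cat.), CH2Cl2, rt
Reagents that add atoms: isopropyl isocyanate, CC(C)N=C=O
Why: Amine-catalysed addition of the phenol to the isocyanate (carbamoylation) installs a secondary carbamate that is a strong directing group for ortho-metalation and can later be removed under mild E1cB conditions.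

Step 3
Reactants: 5 3,5-bis(methoxymethoxy)phenyl N-isopropylcarbamate; 6 chlorotrimethylsilane; 7 prenyl bromide (1-bromo-3-methylbut-2-ene)
Product: 13 3,5-bis(methoxymethoxy)-2-(3-methylbut-2-en-1-yl)-6-(trimethylsilyl)phenyl N-isopropylcarbamate, via N-silyl carbamate 8 (not isolated), via first aryllithium 9 (not isolated), via disilyl carbamate 10 (not isolated), via second aryllithium 11 (not isolated), via N-silyl prenyl carbamate 12 (not isolated)
Conditions: TBSOTf, TMEDA, Et2O, 0 °C → rt; n-BuLi, TMEDA, −78 °C; Me3SiCl (1.0 equiv), −78 °C → rt; recool, n-BuLi, TMEDA, −78 °C; CuBr·SMe2 (10 mol %), prenyl bromide, −78 → −40 °C; aq. NaHSO4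
Reagents that add atoms: chlorotrimethylsilane, C[Si](C)(C)Cl; prenyl bromide, CC(C)=CCBr
Why: Two consecutive directed ortho-metalations of the carbamate, N-silylated once in situ, should take place at C2 and then at C6, the two positions flanked by the carbamate (the strongest director on the ring) and one OMOM group, in preference to C4 between the two weaker OMOM directors; the silyl quench places the group that later triggers aryne formation, copper-catalysed SN2 allylation of the second aryllithium gives the linear prenyl group, silicon goes in first so that no benzylic–allylic CH2 is present in either lithiation, and the N-silyl group is lost on acidic work-up.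

Step 4
Reactants: 13 3,5-bis(methoxymethoxy)-2-(3-methylbut-2-en-1-yl)-6-(trimethylsilyl)phenyl N-isopropylcarbamate; 14 N-phenylbis(trifluoromethanesulfonimide)
Product: 16 3,5-bis(methoxymethoxy)-2-(3-methylbut-2-en-1-yl)-6-(trimethylsilyl)phenyl trifluoromethanesulfonate, via phenol 15 (not isolated)
Conditions: DBU, Et2NH, MeCN, 40 °C; then PhNTf2, 40 °C
Reagents that add atoms: N-phenylbis(trifluoromethanesulfonimide), O=S(=O)(N(c1ccccc1)S(=O)(=O)C(F)(F)F)C(F)(F)F
Why: E1cB fragmentation of the secondary carbamate (N–H deprotonation, loss of isopropyl isocyanate, which Et2NH scavenges as a urea) frees the phenoxide without protodesilylation, and in situ O-sulfonylation gives the ortho-silylaryl triflate aryne precursor.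

Step 5
Reactants: 16 3,5-bis(methoxymethoxy)-2-(3-methylbut-2-en-1-yl)-6-(trimethylsilyl)phenyl trifluoromethanesulfonate; 17 benzoic acid
Product: 20 [2-hydroxy-4,6-bis(methoxymethoxy)-3-(3-methylbut-2-en-1-yl)phenyl](phenyl)methanone, via aryne 18 (not isolated), via aryl anion 19 (not isolated)
Conditions: PhCO2H (1.2 equiv), CsF (4 equiv), THF, 125 °C (sealed tube)
Reagents that add atoms: benzoic acid, OC(=O)c1ccccc1
Why: Fluoride attacks silicon of 16 and the resulting aryl anion expels the neighbouring triflate to give aryne 18, whose triple bond lies between the former C–OTf carbon (C1, flanked by the prenyl-bearing C6) and the former C–Si carbon (C2, flanked by the MOM-oxygenated C3). Benzoate, formed from 17 and CsF, should add through oxygen to C1 because the σ-withdrawing C3–O bond widens the internal angle at C1 and stabilises the negative charge that develops at C2, an electronic bias expected to outweigh the small steric penalty of the prenyl CH2 next to C1. Aryl anion 19 then attacks the ester carbonyl beside it through a four-membered tetrahedral adduct, and C–O cleavage gives the chelated phenoxide of 20, so the aryne has formally inserted into the acyl C–O bond of the acid and the new aryl–C(=O) bond joins the two fragments. The closest known reaction type is the CsF-mediated intermolecular C–O addition of carboxylic acids to arynes giving ortho-hydroxyaryl ketones, an anionic Fries-type 1,3 O-to-C acyl shift. No ring is closed and no stereocentre is formed. The step needs regioselective attack (secured by the OMOM group beside the triple bond), acyl transfer ahead of protonation of 19 (favoured by the high temperature and the small excess of acid) and tolerance of the prenyl alkene (an intramolecular ene reaction is geometrically impossible across a one-carbon tether).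

Step 6
Reactants: 20 [2-hydroxy-4,6-bis(methoxymethoxy)-3-(3-methylbut-2-en-1-yl)phenyl](phenyl)methanone
Product: 21 [2,4,6-trihydroxy-3-(3-methylbut-2-en-1-yl)phenyl](phenyl)methanone
Conditions: HCl (3 M aq.), MeOH, 40 °C
Reagents that add atoms: none
Why: Acid-catalysed acetal methanolysis should remove both MOM groups under conditions mild enough to leave the ortho-prenylphenol uncyclised.

Step 7
Reactants: 21 [2,4,6-trihydroxy-3-(3-methylbut-2-en-1-yl)phenyl](phenyl)methanone; 22 3-chloro-3-methylbut-1-yne
Product: 23 {2,6-dihydroxy-4-[(2-methylbut-3-yn-2-yl)oxy]-3-(3-methylbut-2-en-1-yl)phenyl}(phenyl)methanone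
Conditions: 3-chloro-3-methylbut-1-yne, K2CO3, KI, CuI (cat.), acetone, reflux
Reagents that add atoms: 3-chloro-3-methylbut-1-yne, CC(C)(Cl)C#C
Why: The 4-OH (para to the carbonyl) is the most acidic hydroxyl and the only one not engaged in a hydrogen bond to the ketone, so copper-assisted O-propargylation (Williamson-type etherification with a tertiary propargylic chloride) should etherify it selectively.

Step 8
Reactants: 23 {2,6-dihydroxy-4-[(2-methylbut-3-yn-2-yl)oxy]-3-(3-methylbut-2-en-1-yl)phenyl}(phenyl)methanone
Product: 26 [5,7-dihydroxy-2,2-dimethyl-8-(3-methylbut-2-en-1-yl)-2H-chromen-6-yl](phenyl)methanone, via allenylphenol 24 (not isolated), via quinone methide 25 (not isolated)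
Conditions: xylene, 140 °C
Reagents that add atoms: none
Why: Aryl propargyl ether Claisen rearrangement to the only free ortho carbon and enolisation give 24, a 1,5-hydrogen shift to the central allene carbon (expected from the free 4-OH, not from the ketone-bound 6-OH) gives 25, and oxa-6π electrocyclisation closes the 2,2-dimethyl-2H-pyran ring, while migration toward the prenyl-bearing ortho carbon is reversible and unproductive.

**Compound list**

1 | phloroglucinol (benzene-1,3,5-triol) | Oc1cc(O)cc(O)c1 | starting material
2 | chloromethyl methyl ether | COCCl | starting material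
3 | 3,5-bis(methoxymethoxy)phenol | COCOc1cc(O)cc(OCOC)c1 | intermediate
4 | isopropyl isocyanate | CC(C)N=C=O | starting material
5 | 3,5-bis(methoxymethoxy)phenyl N-isopropylcarbamate | COCOc1cc(OCOC)cc(OC(=O)NC(C)C)c1 | intermediate
6 | chlorotrimethylsilane | C[Si](C)(C)Cl | starting material
7 | prenyl bromide (1-bromo-3-methylbut-2-ene) | CC(C)=CCBr | starting material
8 | 3,5-bis(methoxymethoxy)phenyl N-(tert-butyldimethylsilyl)-N-isopropylcarbamate | COCOc1cc(OCOC)cc(OC(=O)N(C(C)C)[Si](C)(C)C(C)(C)C)c1 | intermediate (not isolated)
9 | 2-lithio-3,5-bis(methoxymethoxy)phenyl N-(tert-butyldimethylsilyl)-N-isopropylcarbamate | COCOc1cc(OCOC)c([Li])c(OC(=O)N(C(C)C)[Si](C)(C)C(C)(C)C)c1 | intermediate (not isolated)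
10 | 3,5-bis(methoxymethoxy)-2-(trimethylsilyl)phenyl N-(tert-butyldimethylsilyl)-N-isopropylcarbamate | COCOc1cc(OCOC)c([Si](C)(C)C)c(OC(=O)N(C(C)C)[Si](C)(C)C(C)(C)C)c1 | intermediate (not isolated)
11 | 6-lithio-3,5-bis(methoxymethoxy)-2-(trimethylsilyl)phenyl N-(tert-butyldimethylsilyl)-N-isopropylcarbamate | COCOc1cc(OCOC)c([Si](C)(C)C)c(OC(=O)N(C(C)C)[Si](C)(C)C(C)(C)C)c1[Li] | intermediate (not isolated)
12 | 3,5-bis(methoxymethoxy)-2-(3-methylbut-2-en-1-yl)-6-(trimethylsilyl)phenyl N-(tert-butyldimethylsilyl)-N-isopropylcarbamate | COCOc1cc(OCOC)c([Si](C)(C)C)c(OC(=O)N(C(C)C)[Si](C)(C)C(C)(C)C)c1CC=C(C)C | intermediate (not isolated)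
13 | 3,5-bis(methoxymethoxy)-2-(3-methylbut-2-en-1-yl)-6-(trimethylsilyl)phenyl N-isopropylcarbamate | COCOc1cc(OCOC)c([Si](C)(C)C)c(OC(=O)NC(C)C)c1CC=C(C)C | intermediate
14 | N-phenylbis(trifluoromethanesulfonimide) | O=S(=O)(N(c1ccccc1)S(=O)(=O)C(F)(F)F)C(F)(F)F | starting material
15 | 3,5-bis(methoxymethoxy)-2-(3-methylbut-2-en-1-yl)-6-(trimethylsilyl)phenol | COCOc1cc(OCOC)c([Si](C)(C)C)c(O)c1CC=C(C)C | intermediate (not isolated)
16 | 3,5-bis(methoxymethoxy)-2-(3-methylbut-2-en-1-yl)-6-(trimethylsilyl)phenyl trifluoromethanesulfonate | COCOc1cc(OCOC)c([Si](C)(C)C)c(OS(=O)(=O)C(F)(F)F)c1CC=C(C)C | intermediate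
17 | benzoic acid | OC(=O)c1ccccc1 | starting material
18 | 3,5-bis(methoxymethoxy)-6-(3-methylbut-2-en-1-yl)benzyne (1,2-didehydrobenzene, triple bond C1–C2) | COCOC1=CC(OCOC)=C(CC=C(C)C)C#C1 | intermediate (not isolated)
19 | caesium [2-(benzoyloxy)-4,6-bis(methoxymethoxy)-3-(3-methylbut-2-en-1-yl)phenyl]ide | COCOc1cc(OCOC)c(CC=C(C)C)c(OC(=O)c2ccccc2)[c-]1.[Cs+] | intermediate (not isolated)
20 | [2-hydroxy-4,6-bis(methoxymethoxy)-3-(3-methylbut-2-en-1-yl)phenyl](phenyl)methanone | COCOc1cc(OCOC)c(CC=C(C)C)c(O)c1C(=O)c1ccccc1 | intermediate
21 | [2,4,6-trihydroxy-3-(3-methylbut-2-en-1-yl)phenyl](phenyl)methanone | Oc1cc(O)c(CC=C(C)C)c(O)c1C(=O)c1ccccc1 | intermediate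
22 | 3-chloro-3-methylbut-1-yne | CC(C)(Cl)C#C | starting material
23 | {2,6-dihydroxy-4-[(2-methylbut-3-yn-2-yl)oxy]-3-(3-methylbut-2-en-1-yl)phenyl}(phenyl)methanone | C#CC(C)(C)Oc1cc(O)c(C(=O)c2ccccc2)c(O)c1CC=C(C)C | intermediate
24 | [2,4,6-trihydroxy-3-(3-methylbuta-1,2-dien-1-yl)-5-(3-methylbut-2-en-1-yl)phenyl](phenyl)methanone | CC(C)=C=Cc1c(O)c(CC=C(C)C)c(O)c(C(=O)c2ccccc2)c1O | intermediate (not isolated)
25 | 4-benzoyl-3,5-dihydroxy-6-(3-methylbut-2-en-1-ylidene)-2-(3-methylbut-2-en-1-yl)cyclohexa-2,4-dien-1-one | CC(C)=CC=C1C(=O)C(CC=C(C)C)=C(O)C(C(=O)c2ccccc2)=C1O | intermediate (not isolated)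
26 | [5,7-dihydroxy-2,2-dimethyl-8-(3-methylbut-2-en-1-yl)-2H-chromen-6-yl](phenyl)methanone | CC(C)=CCc1c(O)c(C(=O)c2ccccc2)c(O)c2c1OC(C)(C)C=C2 | target

**Step count and risks**

Total step count: 8. Longest linear sequence: 8 (fully linear from phloroglucinol).

Steps most likely to fail, riskiest first:

Step 5. The aryl anion may be protonated before the acyl shift, which gives O-arylation (an aryl benzoate) instead of C–O insertion. The aryne may also be consumed by fluoride or by intermolecular ene reaction with prenyl groups. The fallback replaces the aryne event by electrophilic acylation followed by C-alkylation. It sets out from 1: Friedel–Crafts benzoylation with benzoyl chloride and AlCl3 in nitrobenzene should give (2,4,6-trihydroxyphenyl)(phenyl)methanone F1. Mono-C-prenylation of F1 with 7 (DBU, THF) then comes back to the route at 21, at the price of statistical mono- versus di-alkylation.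

Step 3. Metalation may occur at the wrong ring position (C4 between the two OMOM groups), the second metalation may stay incomplete in the presence of the salts of the first, the carbamoyl group may migrate to a lithiated carbon on warming, or allylation may proceed with SN2′ transposition. The fallback places silicon by halogen–metal exchange with a 1,3 O-to-C silyl shift and the prenyl group by sigmatropic rearrangement, with no directed metalation and no carbamate. It sets out from 3: amine-catalysed ortho-bromination (N-bromosuccinimide, cat. i-Pr2NH, CH2Cl2) gives 2-bromo-3,5-bis(methoxymethoxy)phenol F2. O-silylation of F2 with hexamethyldisilazane gives [2-bromo-3,5-bis(methoxymethoxy)phenoxy]trimethylsilane F3. Treatment of F3 with n-BuLi (THF, −78 °C; bromine–lithium exchange then retro-Brook rearrangement) and work-up with aqueous NH4Cl gives 3,5-bis(methoxymethoxy)-2-(trimethylsilyl)phenol F4. O-allylation of F4 with methyl 2-methylbut-3-en-2-yl carbonate and Pd(PPh3)4 gives the 1,1-dimethylallyl ether {2,4-bis(methoxymethoxy)-6-[(2-methylbut-3-en-2-yl)oxy]phenyl}trimethylsilane F5. Aromatic Claisen rearrangement of F5 (toluene, 110 °C) to the free ortho carbon, with allyl inversion, should give phenol 15, where the fallback comes back to the route; 15 is here isolated and triflated with 14 and DBU as in the second stage of step 4 to give 16.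

Step 7. Etherification may be unselective among the three hydroxyls, the tertiary propargylic chloride may be lost by elimination, or C-alkylation of the electron-rich ring may compete. The fallback builds the pyran ring by condensation instead of etherification and rearrangement. It sets out from 21: heating with 3-methylbut-2-enal and catalytic ethylenediammonium diacetate in toluene should give, by aldol-type condensation at the only free ring carbon and loss of water, quinone methide 25, whose oxa-6π electrocyclisation at the non-chelated oxygen leads to 26, where the fallback comes back to the route at the target. This path makes no compound outside the compound list (entry F0).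

Further compounds
F1 | step 5 | (2,4,6-trihydroxyphenyl)(phenyl)methanone | O=C(c1ccccc1)c1c(O)cc(O)cc1O
F2 | step 3 | 2-bromo-3,5-bis(methoxymethoxy)phenol | COCOc1cc(O)c(Br)c(OCOC)c1
F3 | step 3 | [2-bromo-3,5-bis(methoxymethoxy)phenoxy]trimethylsilane | COCOc1cc(O[Si](C)(C)C)c(Br)c(OCOC)c1
F4 | step 3 | 3,5-bis(methoxymethoxy)-2-(trimethylsilyl)phenol | COCOc1cc(O)c([Si](C)(C)C)c(OCOC)c1
F5 | step 3 | {2,4-bis(methoxymethoxy)-6-[(2-methylbut-3-en-2-yl)oxy]phenyl}trimethylsilane | C=CC(C)(C)Oc1cc(OCOC)cc(OCOC)c1[Si](C)(C)C
F0 | step 7 | none | none
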